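## Retrosynthetic overview

- Feature used: in the cyclopentane ring C8–C12 (prostanoid numbering), C10 is the only ring CH2 and lies between the two carbinol carbons C9 and C11. C12 carries two carbons at the alcohol oxidation level or above (ring carbon C11 and side-chain carbon C13), so C12 can be carried as a prochiral CH(CH2OSi)2 unit and the ring closed last at C10–C11.
- PGF1α ⇒ C13 aldehyde + dimethyl (2-oxoheptyl)phosphonate (C13=C14 by Horner–Wadsworth–Emmons, C15 by reagent-controlled reduction, C9 by hydride reduction) ⇒ 11,13-bis-silylated cyclopentanone.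
- Cyclopentanone ⇒ acyclic C10 diazoketone: carbenoid insertion into a C–H bond of one CH2OTBS arm forms C10–C11, the only ring of the target, and the C11 and C12 stereocentres.
- Diazoketone ⇒ α-branched acid ⇒ auxiliary-controlled alkylation (C7–C8, sets C8) of an imide built from diethyl allylmalonate (C8, C9, C11–C13) with a propargylic bromide built from hex-5-ynoic acid (C1–C7).

Key step: step 13

Remark: hex-5-ynoic acid is taken in place of its methyl ester, so that the acetylide can be formed as a carboxylate dianion with no ester present. The (R)-benzyloxazolidinone is the auxiliary enantiomer that leads to the natural 8R configuration.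

## Route

Step 1
Reactants: 1 diethyl allylmalonate
Product: 2 2-(prop-2-enyl)propane-1,3-diol
Conditions: LiAlH4, THF, 0 °C → rt; then H2O, aq. NaOH
Reagents that add atoms: none
Why: LiAlH4 reduces both malonate ester groups to primary alcohols and leaves the isolated alkene untouched (ester reduction).

Step 2
Reactants: 2 2-(prop-2-enyl)propane-1,3-diol
Product: 3 2-allyl-1,3-bis(tert-butyldimethylsilyloxy)propane
Conditions: TBSCl, imidazole, DMF, rt
Reagents that add atoms: tert-butyldimethylsilyl chloride, CC(C)(C)[Si](C)(C)Cl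
Why: Silylation of both primary hydroxyl groups of a symmetrical diol, so no selectivity is needed.

Step 3
Reactants: 3 2-allyl-1,3-bis(tert-butyldimethylsilyloxy)propane
Product: 5 4-(tert-butyldimethylsilyloxy)-3-(tert-butyldimethylsilyloxymethyl)butanal, via ozonide 4 (not isolated)
Conditions: O3, CH2Cl2, −78 °C; then PPh3, −78 °C → rt
Reagents that add atoms: ozone, [O-][O+]=O
Why: Ozonolysis with reductive work-up cleaves the terminal alkene to the aldehyde one carbon shorter, and silyl ethers are inert to ozone.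

Step 4
Reactants: 5 4-(tert-butyldimethylsilyloxy)-3-(tert-butyldimethylsilyloxymethyl)butanal
Product: 6 4-(tert-butyldimethylsilyloxy)-3-(tert-butyldimethylsilyloxymethyl)butanoic acid
Conditions: NaClO2, NaH2PO4, 2-methylbut-2-ene, t-BuOH/H2O, rt
Reagents that add atoms: sodium chlorite, [Na+].[O-]Cl=O
Why: Pinnick oxidation converts the aldehyde into the acid under buffered conditions that primary TBS ethers tolerate, with 2-methylbut-2-ene trapping the hypochlorous acid.

Step 5
Reactants: 6 4-(tert-butyldimethylsilyloxy)-3-(tert-butyldimethylsilyloxymethyl)butanoic acid; 7 (4R)-4-benzyl-1,3-oxazolidin-2-one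
Product: 9 (4R)-4-benzyl-3-[4-(tert-butyldimethylsilyloxy)-3-(tert-butyldimethylsilyloxymethyl)butanoyl]-1,3-oxazolidin-2-one, via mixed pivalic anhydride 8 (not isolated)
Conditions: PivCl, Et3N, THF, −20 °C; then LiCl, 7, −20 °C → rt
Reagents that add atoms: pivaloyl chloride, CC(C)(C)C(=O)Cl (acyl group in intermediate 8 only)
Why: N-acylation of the oxazolidinone through the mixed pivalic anhydride, which is attacked at its less hindered acyl carbon.

Step 6
Reactants: 10 hex-5-ynoic acid
Product: 12 7-hydroxyhept-5-ynoic acid, via lithium 6-lithiohex-5-ynoate 11 (not isolated)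
Conditions: n-BuLi (2.2 equiv), THF, −78 → 0 °C; (CH2O)n, 0 °C → rt; then 1 M HCl
Reagents that add atoms: n-butyllithium, [Li]CCCC (lithium in intermediate 11 only); formaldehyde as paraformaldehyde, C=O
Why: The carboxylate shields C1 while the second equivalent of base forms the acetylide, which adds to formaldehyde (alkynylation of an aldehyde).

Step 7
Reactants: 12 7-hydroxyhept-5-ynoic acid
Product: 13 methyl 7-hydroxyhept-5-ynoate
Conditions: MeOH, H2SO4 (cat.), rt
Reagents that add atoms: methanol, CO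
Why: Fischer esterification, under which a primary propargylic alcohol is stable.

Step 8
Reactants: 13 methyl 7-hydroxyhept-5-ynoate
Product: 14 methyl 7-bromohept-5-ynoate
Conditions: CBr4, PPh3, CH2Cl2, 0 °C
Reagents that add atoms: carbon tetrabromide, BrC(Br)(Br)Br
Why: Appel bromination turns the primary propargylic alcohol into the bromide under neutral conditions that spare ester and alkyne.

Step 9
Reactants: 9 (4R)-4-benzyl-3-[4-(tert-butyldimethylsilyloxy)-3-(tert-butyldimethylsilyloxymethyl)butanoyl]-1,3-oxazolidin-2-one; 14 methyl 7-bromohept-5-ynoate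
Product: 16 methyl (8R)-9-[(4R)-4-benzyl-2-oxo-1,3-oxazolidin-3-yl]-8-[1,3-bis(tert-butyldimethylsilyloxy)propan-2-yl]-9-oxonon-5-ynoate, via sodium Z-enolate 15 (not isolated)
Conditions: NaN(SiMe3)2, THF, −78 °C; then 14, −78 → −40 °C
Reagents that add atoms: sodium bis(trimethylsilyl)amide, [Na+].C[Si](C)(C)[N-][Si](C)(C)C (sodium in intermediate 15 only)
Why: Evans asymmetric alkylation: the chelated Z-enolate is alkylated by the reactive propargylic bromide on the face opposite the benzyl group of the (R)-auxiliary, which sets C8 as R.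

Step 10
Reactants: 16 methyl (8R)-9-[(4R)-4-benzyl-2-oxo-1,3-oxazolidin-3-yl]-8-[1,3-bis(tert-butyldimethylsilyloxy)propan-2-yl]-9-oxonon-5-ynoate
Product: 17 methyl (8R)-9-[(4R)-4-benzyl-2-oxo-1,3-oxazolidin-3-yl]-8-[1,3-bis(tert-butyldimethylsilyloxy)propan-2-yl]-9-oxononanoate
Conditions: H2 (1 atm), 5% Pt/C, EtOAc, rt
Reagents that add atoms: none
Why: Catalytic hydrogenation saturates the alkyne so that no π bond can intercept the later carbenoid; platinum is chosen to limit double-bond migration toward C8, and imide, ester and silyl ethers are inert.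

Step 11
Reactants: 17 methyl (8R)-9-[(4R)-4-benzyl-2-oxo-1,3-oxazolidin-3-yl]-8-[1,3-bis(tert-butyldimethylsilyloxy)propan-2-yl]-9-oxononanoate
Product: 19 (2R)-2-[1,3-bis(tert-butyldimethylsilyloxy)propan-2-yl]-9-methoxy-9-oxononanoic acid, via peroxy acid 18 (not isolated)
Conditions: LiOH, H2O2, THF/H2O, 0 °C; then aq. Na2SO3; 1 M HCl to pH 3
Reagents that add atoms: hydrogen peroxide, OO
Why: Hydroperoxide cleavage of the Evans imide: the α-effect nucleophile attacks the exocyclic imide carbonyl much faster than hydroxide attacks the methyl ester at 0 °C, sulfite reduces the peroxy acid, and C8 is not epimerised.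

Step 12
Reactants: 19 (2R)-2-[1,3-bis(tert-butyldimethylsilyloxy)propan-2-yl]-9-methoxy-9-oxononanoic acid
Product: 21 methyl (8R)-8-[1,3-bis(tert-butyldimethylsilyloxy)propan-2-yl]-10-diazo-9-oxodecanoate, via isobutyl carbonic anhydride 20 (not isolated)
Conditions: i-BuOCOCl, N-methylmorpholine, THF, −15 °C; then CH2N2, Et2O, 0 °C → rt
Reagents that add atoms: isobutyl chloroformate, CC(C)COC(=O)Cl (in intermediate 20 only); diazomethane, C=[N+]=[N-]
Why: Acylation of diazomethane by a mixed carbonic anhydride (first stage of an Arndt–Eistert sequence), which keeps α-stereocentres intact and avoids an acyl chloride that could lactonise onto a γ-silyloxy group.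

Step 13
Reactants: 21 methyl (8R)-8-[1,3-bis(tert-butyldimethylsilyloxy)propan-2-yl]-10-diazo-9-oxodecanoate
Product: 22 methyl 7-[(1R,2S,3R)-3-(tert-butyldimethylsilyloxy)-2-(tert-butyldimethylsilyloxymethyl)-5-oxocyclopentyl]heptanoate
Conditions: Rh2(OAc)4 (1 mol %), CH2Cl2, rt, slow addition of 21
Reagents that add atoms: none
Why: Proposed new method: Rh2(OAc)4 (divalent rhodium) takes N2 from the diazoketone, and the electrophilic rhodium carbenoid at C10 inserts, in a concerted three-centre step with hydride-transfer character, into a C–H bond of one CH2OTBS arm that the adjacent oxygen makes electron-rich, forming C10–C11; the closest known reaction type is the dirhodium-catalysed 1,5 C–H insertion of α-diazoketones next to an ether oxygen that gives trans-substituted 3-alkoxycyclopentanones, and the untested part is the choice between two diastereotopic arms. The cyclopentanone (C8–C12) closes by 1,5 insertion through a chair-like six-centre array C10–C9–C8–C12–C11–H. C12 becomes stereogenic by the choice of arm and C11 by the choice of hydrogen, both steered by the preset C8 centre: in the preferred chair the C8 chain, the spectator CH2OTBS group on C12 and the OTBS group on C11 are all pseudo-equatorial, which leads to the 8,12-trans-11,12-trans isomer needed. The step also needs site selectivity for the oxygen-activated arm C–H over the unactivated C6–H that is equally 1,5-related, and chemoselectivity for insertion over oxonium ylide formation or addition to a π bond; the silyloxy activation, the bulk of the TBS groups and the fully saturated α chain are expected to secure these. C8 is not touched, and its trans relation to C12 is also the thermodynamically preferred one at this enolisable centre.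

Step 14
Reactants: 22 methyl 7-[(1R,2S,3R)-3-(tert-butyldimethylsilyloxy)-2-(tert-butyldimethylsilyloxymethyl)-5-oxocyclopentyl]heptanoate
Product: 23 methyl 7-[(1R,2S,3R,5S)-3-(tert-butyldimethylsilyloxy)-2-(tert-butyldimethylsilyloxymethyl)-5-hydroxycyclopentyl]heptanoate
Conditions: LiBH(s-Bu)3, THF, −78 °C; then aq. NH4Cl
Reagents that add atoms: none
Why: Bulky-hydride reduction: the hydride should approach C9 from the β face, anti to the adjacent C8 chain and to the 11-silyloxy group, giving the 9α (9S) alcohol as in the reduction of 11-silylated PGE-type ketones, while the methyl ester is not reduced at −78 °C.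

Step 15
Reactants: 23 methyl 7-[(1R,2S,3R,5S)-3-(tert-butyldimethylsilyloxy)-2-(tert-butyldimethylsilyloxymethyl)-5-hydroxycyclopentyl]heptanoate
Product: 24 methyl 7-[(1R,2S,3R,5S)-3-(tert-butyldimethylsilyloxy)-5-hydroxy-2-(hydroxymethyl)cyclopentyl]heptanoate
Conditions: HF·pyridine, pyridine, THF, 0 °C
Reagents that add atoms: none
Why: Buffered HF·pyridine cleaves the unhindered primary TBS ether much faster than the secondary one at C11 (sterically controlled selective desilylation).

Step 16
Reactants: 24 methyl 7-[(1R,2S,3R,5S)-3-(tert-butyldimethylsilyloxy)-5-hydroxy-2-(hydroxymethyl)cyclopentyl]heptanoate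
Product: 25 methyl 7-[(1R,2R,3R,5S)-3-(tert-butyldimethylsilyloxy)-2-formyl-5-hydroxycyclopentyl]heptanoate
Conditions: TEMPO (cat.), PhI(OAc)2, CH2Cl2, rt; used crude
Reagents that add atoms: none
Why: Oxoammonium (TEMPO) oxidation is strongly selective for primary over secondary alcohols, so C13 gives the aldehyde while the 9-hydroxyl stays; the trans relation of 9-OH and C13 rules out lactol formation.

Step 17
Reactants: 25 methyl 7-[(1R,2R,3R,5S)-3-(tert-butyldimethylsilyloxy)-2-formyl-5-hydroxycyclopentyl]heptanoate; 26 dimethyl (2-oxoheptyl)phosphonate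
Product: 27 methyl 7-[(1R,2R,3R,5S)-3-(tert-butyldimethylsilyloxy)-5-hydroxy-2-[(1E)-3-oxooct-1-enyl]cyclopentyl]heptanoate
Conditions: LiCl, i-Pr2NEt, MeCN, rt
Reagents that add atoms: none
Why: Horner–Wadsworth–Emmons olefination under Masamune–Roush conditions gives the E enone with a base mild enough to avoid β-elimination of the 11-silyloxy group and epimerisation at C12, and tolerates the free hydroxyl.

Step 18
Reactants: 27 methyl 7-[(1R,2R,3R,5S)-3-(tert-butyldimethylsilyloxy)-5-hydroxy-2-[(1E)-3-oxooct-1-enyl]cyclopentyl]heptanoate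
Product: 28 methyl 7-[(1R,2R,3R,5S)-3-(tert-butyldimethylsilyloxy)-5-hydroxy-2-[(1E,3S)-3-hydroxyoct-1-enyl]cyclopentyl]heptanoate
Conditions: (R)-2-methyl-CBS-oxazaborolidine, catecholborane (excess), toluene, −78 °C
Reagents that add atoms: none
Why: Corey–Bakshi–Shibata reduction: with the alkenyl group acting as the larger ketone substituent, the (R)-oxazaborolidine should deliver hydride to the face that gives the 15S allylic alcohol, and catecholborane gives 1,2-reduction without touching the ester.

Step 19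
Reactants: 28 methyl 7-[(1R,2R,3R,5S)-3-(tert-butyldimethylsilyloxy)-5-hydroxy-2-[(1E,3S)-3-hydroxyoct-1-enyl]cyclopentyl]heptanoate
Product: 29 methyl 7-[(1R,2R,3R,5S)-3,5-dihydroxy-2-[(1E,3S)-3-hydroxyoct-1-enyl]cyclopentyl]heptanoate (PGF1α methyl ester)
Conditions: HF·pyridine, MeCN, 0 °C → rt
Reagents that add atoms: none
Why: Fluoride-mediated cleavage of the remaining secondary TBS ether under conditions that spare the allylic alcohol and the ester.

Step 20
Reactants: 29 PGF1α methyl ester
Product: 30 prostaglandin F1α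
Conditions: LiOH, THF/MeOH/H2O, rt; then 1 M HCl to pH 4
Reagents that add atoms: lithium hydroxide, [Li+].[OH-]
Why: Saponification of the methyl ester; no stereocentre is α to a carbonyl at this stage, and mild acidification avoids allylic ionisation at C15.

## Compound list

1 | diethyl allylmalonate | C=CCC(C(=O)OCC)C(=O)OCC | starting material
2 | 2-(prop-2-enyl)propane-1,3-diol | C=CCC(CO)CO | intermediate
3 | 2-allyl-1,3-bis(tert-butyldimethylsilyloxy)propane | C=CCC(CO[Si](C)(C)C(C)(C)C)CO[Si](C)(C)C(C)(C)C | intermediate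
4 | 3-[3-(tert-butyldimethylsilyloxy)-2-(tert-butyldimethylsilyloxymethyl)propyl]-1,2,4-trioxolane (ozonide) | C1OC(CC(CO[Si](C)(C)C(C)(C)C)CO[Si](C)(C)C(C)(C)C)OO1 | intermediate (not isolated)
5 | 4-(tert-butyldimethylsilyloxy)-3-(tert-butyldimethylsilyloxymethyl)butanal | O=CCC(CO[Si](C)(C)C(C)(C)C)CO[Si](C)(C)C(C)(C)C | intermediate
6 | 4-(tert-butyldimethylsilyloxy)-3-(tert-butyldimethylsilyloxymethyl)butanoic acid | OC(=O)CC(CO[Si](C)(C)C(C)(C)C)CO[Si](C)(C)C(C)(C)C | intermediate
7 | (4R)-4-benzyl-1,3-oxazolidin-2-one | O=C1N[C@H](Cc2ccccc2)CO1 | starting material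
8 | 4-(tert-butyldimethylsilyloxy)-3-(tert-butyldimethylsilyloxymethyl)butanoic pivalic anhydride | CC(C)(C)C(=O)OC(=O)CC(CO[Si](C)(C)C(C)(C)C)CO[Si](C)(C)C(C)(C)C | intermediate (not isolated)
9 | (4R)-4-benzyl-3-[4-(tert-butyldimethylsilyloxy)-3-(tert-butyldimethylsilyloxymethyl)butanoyl]-1,3-oxazolidin-2-one | O=C1OC[C@@H](Cc2ccccc2)N1C(=O)CC(CO[Si](C)(C)C(C)(C)C)CO[Si](C)(C)C(C)(C)C | intermediate
10 | hex-5-ynoic acid | C#CCCCC(=O)O | starting material
11 | lithium 6-lithiohex-5-ynoate | [Li]C#CCCCC(=O)O[Li] | intermediate (not isolated)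
12 | 7-hydroxyhept-5-ynoic acid | OCC#CCCCC(=O)O | intermediate
13 | methyl 7-hydroxyhept-5-ynoate | OCC#CCCCC(=O)OC | intermediate
14 | methyl 7-bromohept-5-ynoate | BrCC#CCCCC(=O)OC | intermediate
15 | sodium Z-enolate of imide 9 | [Na]O/C(=C\C(CO[Si](C)(C)C(C)(C)C)CO[Si](C)(C)C(C)(C)C)N1[C@H](Cc2ccccc2)COC1=O | intermediate (not isolated)
16 | methyl (8R)-9-[(4R)-4-benzyl-2-oxo-1,3-oxazolidin-3-yl]-8-[1,3-bis(tert-butyldimethylsilyloxy)propan-2-yl]-9-oxonon-5-ynoate | O=C1OC[C@@H](Cc2ccccc2)N1C(=O)[C@H](CC#CCCCC(=O)OC)C(CO[Si](C)(C)C(C)(C)C)CO[Si](C)(C)C(C)(C)C | intermediate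
17 | methyl (8R)-9-[(4R)-4-benzyl-2-oxo-1,3-oxazolidin-3-yl]-8-[1,3-bis(tert-butyldimethylsilyloxy)propan-2-yl]-9-oxononanoate | O=C1OC[C@@H](Cc2ccccc2)N1C(=O)[C@H](CCCCCCC(=O)OC)C(CO[Si](C)(C)C(C)(C)C)CO[Si](C)(C)C(C)(C)C | intermediate
18 | (2R)-2-[1,3-bis(tert-butyldimethylsilyloxy)propan-2-yl]-9-methoxy-9-oxononaneperoxoic acid | OOC(=O)[C@H](CCCCCCC(=O)OC)C(CO[Si](C)(C)C(C)(C)C)CO[Si](C)(C)C(C)(C)C | intermediate (not isolated)
19 | (2R)-2-[1,3-bis(tert-butyldimethylsilyloxy)propan-2-yl]-9-methoxy-9-oxononanoic acid | OC(=O)[C@H](CCCCCCC(=O)OC)C(CO[Si](C)(C)C(C)(C)C)CO[Si](C)(C)C(C)(C)C | intermediate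
20 | (2R)-2-[1,3-bis(tert-butyldimethylsilyloxy)propan-2-yl]-9-methoxy-9-oxononanoic isobutyl carbonic anhydride | CC(C)COC(=O)OC(=O)[C@H](CCCCCCC(=O)OC)C(CO[Si](C)(C)C(C)(C)C)CO[Si](C)(C)C(C)(C)C | intermediate (not isolated)
21 | methyl (8R)-8-[1,3-bis(tert-butyldimethylsilyloxy)propan-2-yl]-10-diazo-9-oxodecanoate | [N-]=[N+]=CC(=O)[C@H](CCCCCCC(=O)OC)C(CO[Si](C)(C)C(C)(C)C)CO[Si](C)(C)C(C)(C)C | intermediate
22 | methyl 7-[(1R,2S,3R)-3-(tert-butyldimethylsilyloxy)-2-(tert-butyldimethylsilyloxymethyl)-5-oxocyclopentyl]heptanoate | CC(C)(C)[Si](C)(C)OC[C@@H]1[C@@H](CCCCCCC(=O)OC)C(=O)C[C@H]1O[Si](C)(C)C(C)(C)C | intermediate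
23 | methyl 7-[(1R,2S,3R,5S)-3-(tert-butyldimethylsilyloxy)-2-(tert-butyldimethylsilyloxymethyl)-5-hydroxycyclopentyl]heptanoate | CC(C)(C)[Si](C)(C)OC[C@@H]1[C@@H](CCCCCCC(=O)OC)[C@@H](O)C[C@H]1O[Si](C)(C)C(C)(C)C | intermediate
24 | methyl 7-[(1R,2S,3R,5S)-3-(tert-butyldimethylsilyloxy)-5-hydroxy-2-(hydroxymethyl)cyclopentyl]heptanoate | OC[C@@H]1[C@@H](CCCCCCC(=O)OC)[C@@H](O)C[C@H]1O[Si](C)(C)C(C)(C)C | intermediate
25 | methyl 7-[(1R,2R,3R,5S)-3-(tert-butyldimethylsilyloxy)-2-formyl-5-hydroxycyclopentyl]heptanoate | O=C[C@@H]1[C@@H](CCCCCCC(=O)OC)[C@@H](O)C[C@H]1O[Si](C)(C)C(C)(C)C | intermediate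
26 | dimethyl (2-oxoheptyl)phosphonate | CCCCCC(=O)CP(=O)(OC)OC | starting material
27 | methyl 7-[(1R,2R,3R,5S)-3-(tert-butyldimethylsilyloxy)-5-hydroxy-2-[(1E)-3-oxooct-1-enyl]cyclopentyl]heptanoate | CCCCCC(=O)/C=C/[C@@H]1[C@@H](CCCCCCC(=O)OC)[C@@H](O)C[C@H]1O[Si](C)(C)C(C)(C)C | intermediate
28 | methyl 7-[(1R,2R,3R,5S)-3-(tert-butyldimethylsilyloxy)-5-hydroxy-2-[(1E,3S)-3-hydroxyoct-1-enyl]cyclopentyl]heptanoate | CCCCC[C@H](O)/C=C/[C@@H]1[C@@H](CCCCCCC(=O)OC)[C@@H](O)C[C@H]1O[Si](C)(C)C(C)(C)C | intermediate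
29 | methyl 7-[(1R,2R,3R,5S)-3,5-dihydroxy-2-[(1E,3S)-3-hydroxyoct-1-enyl]cyclopentyl]heptanoate (PGF1α methyl ester) | CCCCC[C@H](O)/C=C/[C@@H]1[C@@H](CCCCCCC(=O)OC)[C@@H](O)C[C@H]1O | intermediate
30 | prostaglandin F1α | CCCCC[C@H](O)/C=C/[C@@H]1[C@@H](CCCCCCC(=O)O)[C@@H](O)C[C@H]1O | target

## Step count and risks

Total step count: 20. Longest linear sequence: 17 steps (steps 1–5 and 9–20, from diethyl allylmalonate); steps 6–8 form the side branch.

Steps most likely to fail:

1. Step 13 (carbenoid C–H insertion). The carbenoid may discriminate poorly between the two diastereotopic arms or between the two hydrogens of the chosen arm. It may also be diverted to insertion at C6–H, to attack on a silyl ether oxygen, or to carbene dimerisation. The fallback uses known chemistry, sets out from bromide 14 and comes back to the route at 29; it replaces the insertion by a conjugate-addition and enolate-trapping assembly on a preformed ring.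
   - NaI in acetone converts 14 into methyl 7-iodohept-5-ynoate F1.
   - (S,E)-tert-Butyl[(1-iodooct-1-en-3-yl)oxy]dimethylsilane is lithiated with t-BuLi and converted with Me2Zn into the lithium alkenyldimethylzincate. This adds 1,4 to (R)-4-(tert-butyldimethylsilyloxy)cyclopent-2-en-1-one, trans to the silyloxy group.
   - The resulting enolate is alkylated with F1 in THF/HMPA, trans to the new side chain, to give methyl 7-[(1R,2R,3R)-3-(tert-butyldimethylsilyloxy)-2-[(1E,3S)-3-(tert-butyldimethylsilyloxy)oct-1-enyl]-5-oxocyclopentyl]hept-5-ynoate F2.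
   - Hydrogenation over Pd/C, stopped after two equivalents of H2, should saturate the alkyne while the 13,14-alkene, shielded by the two silyloxy groups, remains. This gives PGE1 methyl ester 11,15-bis(tert-butyldimethylsilyl) ether F3.
   - LiBH(s-Bu)3 at −78 °C gives PGF1α methyl ester 11,15-bis(tert-butyldimethylsilyl) ether F4, and HF·pyridine in MeCN gives 29.

2. Step 18 (C15 reduction). Facial selectivity at C15 rests on reagent control alone on a flexible enone, the free 9-hydroxyl consumes borane, and 1,4-reduction may compete. The fallback sets out from aldehyde 25 and comes back at 28; it brings in C15 with its configuration already fixed.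
   - Methylenation of 25 with Ph3P=CH2 (from Ph3PCH3Br and KN(SiMe3)2, THF, −78 → 0 °C) gives methyl 7-[(1R,2R,3R,5S)-3-(tert-butyldimethylsilyloxy)-2-ethenyl-5-hydroxycyclopentyl]heptanoate F5.
   - Cross-metathesis of F5 with an excess of (S)-oct-1-en-3-ol, using second-generation Hoveyda–Grubbs catalyst in CH2Cl2 at 40 °C, should give the E allylic alcohol 28 directly.

3. Step 11 (auxiliary cleavage). At the hindered α,β-branched imide, hydroperoxide attack may become slow enough for hydrolysis of the C1 methyl ester or endocyclic opening of the oxazolidinone to compete. The fallback sets out from 17 and comes back at 19; it uses a sulfur nucleophile that does not touch a methyl ester.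
   - LiSCH2Ph (from PhCH2SH and n-BuLi, THF, 0 °C) displaces the auxiliary and gives methyl (8R)-9-(benzylsulfanyl)-8-[1,3-bis(tert-butyldimethylsilyloxy)propan-2-yl]-9-oxononanoate F6.
   - AgNO3 with 2,6-lutidine in THF/H2O hydrolyses the thioester F6 to 19 under near-neutral conditions.

## Further compounds

F1 | step 13 | methyl 7-iodohept-5-ynoate | ICC#CCCCC(=O)OC
F2 | step 13 | methyl 7-[(1R,2R,3R)-3-(tert-butyldimethylsilyloxy)-2-[(1E,3S)-3-(tert-butyldimethylsilyloxy)oct-1-enyl]-5-oxocyclopentyl]hept-5-ynoate | CCCCC[C@H](O[Si](C)(C)C(C)(C)C)/C=C/[C@@H]1[C@@H](CC#CCCCC(=O)OC)C(=O)C[C@H]1O[Si](C)(C)C(C)(C)C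
F3 | step 13 | methyl 7-[(1R,2R,3R)-3-(tert-butyldimethylsilyloxy)-2-[(1E,3S)-3-(tert-butyldimethylsilyloxy)oct-1-enyl]-5-oxocyclopentyl]heptanoate | CCCCC[C@H](O[Si](C)(C)C(C)(C)C)/C=C/[C@@H]1[C@@H](CCCCCCC(=O)OC)C(=O)C[C@H]1O[Si](C)(C)C(C)(C)C
F4 | step 13 | methyl 7-[(1R,2R,3R,5S)-3-(tert-butyldimethylsilyloxy)-2-[(1E,3S)-3-(tert-butyldimethylsilyloxy)oct-1-enyl]-5-hydroxycyclopentyl]heptanoate | CCCCC[C@H](O[Si](C)(C)C(C)(C)C)/C=C/[C@@H]1[C@@H](CCCCCCC(=O)OC)[C@@H](O)C[C@H]1O[Si](C)(C)C(C)(C)C
F5 | step 18 | methyl 7-[(1R,2R,3R,5S)-3-(tert-butyldimethylsilyloxy)-2-ethenyl-5-hydroxycyclopentyl]heptanoate | C=C[C@@H]1[C@@H](CCCCCCC(=O)OC)[C@@H](O)C[C@H]1O[Si](C)(C)C(C)(C)C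
F6 | step 11 | methyl (8R)-9-(benzylsulfanyl)-8-[1,3-bis(tert-butyldimethylsilyloxy)propan-2-yl]-9-oxononanoate | O=C(SCc1ccccc1)[C@H](CCCCCCC(=O)OC)C(CO[Si](C)(C)C(C)(C)C)CO[Si](C)(C)C(C)(C)C
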